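**Assumptions (one line each)**
- The target has no stereocenters. The large macrocycle has no stable planar or axial chirality, so "single enantiomer" has no meaning here.
- I read the CH2 chain in the SMILES as 14 carbons.

**Retrosynthetic overview**
1. The target is the tri-phenol obtained by global BBr3 demethylation of trimethyl ether **11**.
2. The only ring formed is the 22-membered diaryl ether in **11**. It comes from an intramolecular aryne O-arylation (new step). Fluoride unmasks a hindered 2,6-dimethoxyphenoxide from its silyl ether and generates a 3-methoxybenzyne from an o-silylaryl triflate. The phenoxide adds meta to the OMe group, which sets the 1,3,5 pattern on ring A.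
3. The aryne precursor is made from a 4-alkylguaiacol unit by ortho-bromination, O-silylation, retro-Brook silyl migration and triflation.
4. The seco chain Ar–(CH2)14–Ar' is built from 1,13-tetradecadiene by two sequential hydroboration/B-alkyl Suzuki couplings with two commercial bromophenols. Both arenes exist before the ring closes.

---

### Route

**Step 1**
Reactants: **1** 4-bromo-2,6-dimethoxyphenol
Product: **2** tert-butyl(4-bromo-2,6-dimethoxyphenoxy)dimethylsilane
Conditions: TBSCl, imidazole, DMF, rt
Reagents that add atoms: TBSCl, CC(C)(C)[Si](C)(C)Cl
Why: Standard silyl protection. It masks the hindered phenol for the Suzuki couplings and the organolithium step, and fluoride removes it in the last ring-forming step.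

**Step 2**
Reactants: **2** aryl bromide; **3** 1,13-tetradecadiene (5 equiv)
Product: **4** tert-butyl[2,6-dimethoxy-4-(tetradec-13-en-1-yl)phenoxy]dimethylsilane
Conditions: (i) 9-BBN-H (1 equiv relative to **2**), **3**, THF, 0 °C to rt; (ii) **2**, Pd(dppf)Cl2 (5 mol %), K3PO4, THF/H2O, 60 °C
Reagents that add atoms: none (9-BBN and Pd leave; **3** is a numbered reactant)
Why: Mono-hydroboration of the excess symmetrical diene gives a terminal B-alkyl-9-BBN, which undergoes a B-alkyl Suzuki–Miyaura coupling (Johnson–Suzuki type). The excess diene suppresses bis-coupling and is recovered.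

**Step 3**
Reactants: **4** terminal alkene; **5** 4-bromo-2-methoxyphenol
Product: **6** tert-butyl{2,6-dimethoxy-4-[14-(4-hydroxy-3-methoxyphenyl)tetradecyl]phenoxy}dimethylsilane
Conditions: (i) 9-BBN-H, THF, rt; (ii) **5**, Pd(dppf)Cl2 (5 mol %), K3PO4 (4 equiv), THF/H2O, 60 °C
Reagents that add atoms: none
Why: Anti-Markovnikov hydroboration gives the primary alkylborane, and a second B-alkyl Suzuki coupling closes the C14 tether. The free guaiacol phenol is tolerated, and ring B is fully substituted and TBS-protected.

**Step 4**
Reactants: **6**
Product: **7** the 2-bromo-phenol (Br ortho to the ring A OH), TBS ether intact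
Conditions: NBS (1.0 equiv), i-Pr2NH (10 mol %), CH2Cl2, –10 °C to rt
Reagents that add atoms: NBS, O=C1CCC(=O)N1Br (adds Br)
Why: Amine-mediated ortho-selective electrophilic bromination of a para-blocked phenol. Ring A is the only ring with a free OH and an open ortho site, and the silyl-protected ring B is hindered.

**Step 5**
Reactants: **7**
Product: **8** the aryl O-TMS ether of **7**
Conditions: HMDS (neat, excess), cat. (NH4)2SO4, 80 °C, 2 h, then evaporate
Reagents that add atoms: HMDS, C[Si](C)(C)N[Si](C)(C)C (adds TMS)
Why: Standard O-silylation. It sets up the anionic O→C silyl migration.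

**Step 6**
Reactants: **8**
Product: **9** the 2-(trimethylsilyl)phenol (TMS at the former C–Br carbon, free OH on ring A)
Conditions: n-BuLi (1.1 equiv), THF, –78 °C to rt; NH4Cl work-up
Reagents that add atoms: none (the TMS group migrates intramolecularly; Bu leaves as BuBr)
Why: Br/Li exchange followed by a 1,3 O→C retro-Brook silyl shift, the classic route to o-silylphenols. The aryl TBS ether on ring B survives at low temperature.

**Step 7**
Reactants: **9**
Product: **10** 4-alkyl-2-methoxy-6-(trimethylsilyl)phenyl triflate, aryne precursor (ring B TBS ether intact)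
Conditions: Tf2O, pyridine, CH2Cl2, –78 °C to 0 °C
Reagents that add atoms: Tf2O, O=S(=O)(C(F)(F)F)OS(=O)(=O)C(F)(F)F (adds Tf)
Why: Standard triflation gives a Kobayashi-type o-silylaryl triflate. The aryl–TMS and aryl–OTBS groups survive these mild conditions.

**Step 8 (key ring-forming step)**
Reactants: **10**
Product: **11** the trimethyl ether macrocycle (22-membered diaryl ether)
Conditions: CsF (10 equiv), MeCN, 50 °C; **10** added by syringe pump over 12 h to give about 2 mM; aqueous work-up
Reagents that add atoms: none (F⁻ leaves as TBSF and TMSF, triflate leaves as CsOTf; the new ring A C–H hydrogen comes from trace water or MeCN)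
Why: Proposed new method: intramolecular aryne O-arylation as a macrocyclization.
- Fluoride removes the TBS group to give the 2,6-dimethoxyphenoxide and removes the TMS group to eliminate triflate, giving a 3-methoxybenzyne.
- The ortho OMe group polarizes the aryne inductively, so the phenoxide adds at the carbon meta to OMe. The carbanion ends up ortho to OMe and is protonated, giving the 1,3,5-trisubstituted ring A.
- The closest known chemistry is intermolecular Kobayashi aryne O-arylation of phenols and aryne cyclizations to small rings. A 22-membered diaryl ether closure, with fluoride unmasking the nucleophile and the aryne precursor at once, has not been shown.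
- Syringe-pump addition keeps the steady-state concentration low, so ring closure competes with oligomerization.
- No stereocenter is formed.

**Step 9**
Reactants: **11**
Product: **12** Robustol
Conditions: BBr3 (6 equiv), CH2Cl2, –78 °C to rt, 12 h; MeOH quench
Reagents that add atoms: none (methyl groups leave as MeBr; the new OH hydrogens come from work-up)
Why: BBr3 cleaves the three aryl methyl ethers. The diaryl ether and the saturated chain are stable at or below rt.

---

### Compound list
1 | 4-bromo-2,6-dimethoxyphenol | COc1cc(Br)cc(OC)c1O | starting material
2 | TBS ether of **1** | COc1cc(Br)cc(OC)c1O[Si](C)(C)C(C)(C)C | intermediate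
3 | 1,13-tetradecadiene | C=CCCCCCCCCCCC=C | starting material
4 | ring B aryl TBS ether bearing a (CH2)12CH=CH2 chain | C=CCCCCCCCCCCCCc1cc(OC)c(O[Si](C)(C)C(C)(C)C)c(OC)c1 | intermediate
5 | 4-bromo-2-methoxyphenol | COc1cc(Br)ccc1O | starting material
6 | seco compound: ring B (TBSO, 2 OMe)–(CH2)14–ring A (OH, OMe) | COc1cc(CCCCCCCCCCCCCCc2ccc(O)c(OC)c2)cc(OC)c1O[Si](C)(C)C(C)(C)C | intermediate
7 | ortho-bromo derivative of **6** | COc1cc(CCCCCCCCCCCCCCc2cc(Br)c(O)c(OC)c2)cc(OC)c1O[Si](C)(C)C(C)(C)C | intermediate
8 | O-TMS ether of **7** | COc1cc(CCCCCCCCCCCCCCc2cc(Br)c(O[Si](C)(C)C)c(OC)c2)cc(OC)c1O[Si](C)(C)C(C)(C)C | intermediate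
9 | o-TMS phenol | COc1cc(CCCCCCCCCCCCCCc2cc([Si](C)(C)C)c(O)c(OC)c2)cc(OC)c1O[Si](C)(C)C(C)(C)C | intermediate
10 | o-silylaryl triflate | COc1cc(CCCCCCCCCCCCCCc2cc([Si](C)(C)C)c(OS(=O)(=O)C(F)(F)F)c(OC)c2)cc(OC)c1O[Si](C)(C)C(C)(C)C | intermediate
11 | trimethyl ether macrocycle | COc1cc2cc(c1)Oc1c(OC)cc(cc1OC)CCCCCCCCCCCCCC2 | intermediate
12 | Robustol | Oc1cc2cc(c1)Oc1c(O)cc(cc1O)CCCCCCCCCCCCCC2 | target

**Total steps:** 9. **Longest linear sequence:** 9 (1 → 2 → 4 → 6 → 7 → 8 → 9 → 10 → 11 → 12, counted as 9 transformations).

**Three steps most likely to fail**
1. **Step 8 (proposed new aryne macrocyclization).** Risks are oligomerization, the minor ortho-attack regioisomer, and trapping of the aryne by solvent or water.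
   - Fallback (known chemistry, different approach): build the diaryl ether first by Ullmann coupling of 4-bromo-2,6-dimethoxyphenol with 1-bromo-3-iodo-5-methoxybenzene (CuI, N,N-dimethylglycine, Cs2CO3, selective at C–I).
   - Then do a double B-alkyl Suzuki coupling with 7-octenyl-9-BBN (from 1,7-octadiene), followed by RCM (Grubbs II, about 1 mM).
   - Finish with H2/Pd-C to saturate the chain and BBr3 to remove the methyl groups.
2. **Step 4 (ortho-bromination).** NBS may over-brominate or touch the electron-rich silyl-protected ring B.
   - Fallback: brominate at the fragment stage. Use 2-bromo-4-iodo-6-methoxyphenol (from guaiacol by NIS then NBS) as the Step 3 partner, with iodide-selective Suzuki coupling that leaves the aryl bromide intact. This removes late-stage bromination.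
3. **Step 6 (retro-Brook).** The silyl shift may be incomplete or may cleave the ring B TBS ether.
   - Fallback: replace Steps 4–6 with directed ortho-metalation. Convert the ring A phenol of **6** to its N,N-diethylcarbamate, then use s-BuLi/TMEDA and TMSCl to silylate C6, then cleave the carbamate (LiAlH4) to give **9**.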